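**Strategy.** The target is cut at the two C3–C1′ bonds that join the four-carbon chains to butenolide rings A and B. In one operation, double C3 lithiation of a C2-symmetric dispiro bis(methyl tetronate) and acylation with two molecules of N-methoxy-N-methylbutanamide attach both chains as ketones. The step exploits the fact that C5A and C5B are quaternary spiro carbons and C4A/C4B carry methoxy groups, so C3A–H and C3B–H are the only acidic sites. The precursor is a trans-cyclobutane-1,2-diol bis(silyl ether) flanked by the two spiro 4-methoxybutenolides, made from L-tartrate through a cyclobutane-1,2-dione. The bromine atoms and the opposite C1′ acetates follow afterwards.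

Key step: step 6

**Labels.** Each butenolide is O1–C2(=O)–C3=C4–C5 (ring A, ring B). C5A and C5B are the spiro carbons; C6 (next to C5A) and C7 (next to C5B) complete the cyclobutane; C1′ is the side-chain carbinol carbon.

**Remarks on the chemistry.**
- The dispiro core is C2-symmetric, so the (1′S)/(1′R) pair of the target is reached from either diastereomer of the C2-symmetric C1′ diol by inverting one arm.
- Both C6 and C7 must be inverted when bromine replaces oxygen; their descriptors stay R only because the priorities change.
- The C4 methoxy groups are exchanged for bromine while C1′ is still a ketone. A free tetronate next to a C1′ leaving group would expel it (E1cB) and scramble C1′.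
- Steps 4 and 6 are two-directional: each consumes two molecules of its small partner per molecule of the cyclobutane component. The second molecule is therefore entered on the line of atom-adding reagents.

Step 1
Reactants: 1 diethyl L-tartrate
Product: 2 diethyl (2R,3R)-2,3-bis(tert-butyldimethylsilyloxy)butanedioate
Conditions: TBSOTf (2.4 equiv), 2,6-lutidine, CH2Cl2, 0 °C to rt
Reagents that add atoms: tert-butyldimethylsilyl trifluoromethanesulfonate, CC(C)(C)[Si](C)(C)OS(=O)(=O)C(F)(F)F
Why: Silyl triflate/lutidine silylation protects both secondary hydroxyls as silyl ethers without touching either stereocentre.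

Step 2
Reactants: 2 diethyl (2R,3R)-2,3-bis(tert-butyldimethylsilyloxy)butanedioate
Product: 3 (3R,4R)-3,4-bis(tert-butyldimethylsilyloxy)-1,2-bis(trimethylsilyloxy)cyclobut-1-ene
Conditions: Na (4.4 equiv), TMSCl (4.5 equiv), toluene, reflux
Reagents that add atoms: chlorotrimethylsilane, C[Si](C)(C)Cl
Why: Rühlmann acyloin condensation couples the two ester groups to the four-membered enediolate, which TMSCl traps while also scavenging ethoxide, so the two carbinol centres should keep their trans (R,R) configuration.

Step 3
Reactants: 3 (3R,4R)-3,4-bis(tert-butyldimethylsilyloxy)-1,2-bis(trimethylsilyloxy)cyclobut-1-ene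
Product: 4 (3R,4R)-3,4-bis(tert-butyldimethylsilyloxy)cyclobutane-1,2-dione
Conditions: Br2 (1.0 equiv), CH2Cl2, −78 °C; volatiles removed, used crude
Reagents that add atoms: none
Why: Bromine oxidation of an enediol bis(silyl ether) to the 1,2-diketone with loss of two TMSBr is the standard entry to cyclobutane-1,2-diones, and anhydrous handling avoids hydrate formation and ring contraction.

Step 4
Reactants: 4 (3R,4R)-3,4-bis(tert-butyldimethylsilyloxy)cyclobutane-1,2-dione; 5 methyl (E)-3-methoxyacrylate (two molecules are incorporated)
Product: 8 dispiro bis(methyl tetronate) bis(TBS ether), via methyl (E)-3-lithio-3-methoxyacrylate 6 (not isolated), via dilithium bis-alkoxide diester adduct 7 (not isolated)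
Conditions: 5 (2.6 equiv), LiN(iPr)2 (LDA, 2.6 equiv), THF, −95 °C; then 4, −95 to 0 °C; AcOH
Reagents that add atoms: methyl (E)-3-methoxyacrylate (the second molecule consumed), CO/C=C/C(=O)OC
Why: β-Lithiation of the methoxyacrylate gives a vinyllithium held cis to the ester, which should add 1,2 to each strained ketone anti to the adjacent silyloxy group (substrate control, the second addition also anti to C4A of the first arm), and each tertiary alkoxide then lactonises onto the cis ester, setting C5A and C5B as one C2-symmetric diastereomer (vinyl-anion tetronate annulation).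

Step 5
Reactants: 9 butanoyl chloride; 10 N,O-dimethylhydroxylamine hydrochloride
Product: 11 N-methoxy-N-methylbutanamide
Conditions: pyridine, CH2Cl2, 0 °C to rt
Reagents that add atoms: none
Why: N-Acylation of the hydroxylamine by the acid chloride is the standard preparation of a Weinreb amide.

Step 6
Reactants: 8 dispiro bis(methyl tetronate) bis(TBS ether); 11 N-methoxy-N-methylbutanamide (two molecules are incorporated)
Product: 14 3A,3B-dibutanoyl dispiro bis(methyl tetronate) bis(TBS ether), via 3A,3B-dilithio bis(methyl tetronate) 12 (not isolated), via bis(lithium N-methoxy-N-methyl hemiaminal alkoxide) 13 (not isolated)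
Conditions: LiN(iPr)2 (LDA, 2.4 equiv), THF, −78 °C; then 11 (3 equiv), −78 to −30 °C; AcOH
Reagents that add atoms: N-methoxy-N-methylbutanamide (the second molecule consumed), CCCC(=O)N(C)OC
Why: LDA should remove the only acidic protons, the vinylic C3A–H and C3B–H, which are acidified by the C2 lactone carbonyls and guided by lithium coordination to the 4-methoxy oxygens, because C5A and C5B are quaternary spiro carbons and no γ-deprotonation is possible. Each of the two C3 vinyllithium centres adds to the carbonyl of its own molecule of the amide, and the five-membered N-methoxy chelate of each tetrahedral lithium alkoxide persists until the acidic quench, so each arm stops at the ketone (Weinreb ketone synthesis) and two butanoyl groups are delivered per molecule of 8. The closest known reaction type is C3 lithiation of 5,5-disubstituted 4-methoxy-2(5H)-furanones followed by trapping with aldehydes or acyl donors. No ring is closed and no stereocentre is formed; C5A, C5B, C6 and C7 are not enolisable and stay untouched. The selectivity needed is site selectivity for C3 over the lactone carbonyls and silyl ethers together with clean two-fold mono-acylation, and the blocked C5 positions, the non-nucleophilic amide base at −78 °C and the chelated intermediate secure it.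

Step 7
Reactants: 14 3A,3B-dibutanoyl dispiro bis(methyl tetronate) bis(TBS ether)
Product: 16 bis(4-bromo-3-butanoylbutenolide) bis(TBS ether), via dilithium bis(3-butanoyltetronate) 15 (not isolated)
Conditions: LiBr (3 equiv), DMF, 60 °C; then (COBr)2 (2.4 equiv), CH2Cl2, −20 to 0 °C; non-aqueous work-up
Reagents that add atoms: oxalyl bromide, O=C(Br)C(=O)Br
Why: Bromide should demethylate by SN2 because the leaving group is a 3-acyltetronate, and the lithium tetronate is then converted by the bromoiminium (Vilsmeier–Haack-type) reagent into the C4 vinyl bromide by addition–elimination without release of HBr, as known for tetronic acids and 3-acyl-4-hydroxypyranones.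

Step 8
Reactants: 16 bis(4-bromo-3-butanoylbutenolide) bis(TBS ether)
Product: 17 (1′R,1′R)-bis(1-hydroxybutyl) bis(4-bromobutenolide) bis(TBS ether)
Conditions: (S)-1-methyl-3,3-diphenyltetrahydro-1H,3H-pyrrolo[1,2-c][1,3,2]oxazaborole ((S)-Me-CBS, 0.4 equiv), BH3·THF (1.4 equiv), THF, −40 °C; MeOH
Reagents that add atoms: none
Why: In this Corey–Bakshi–Shibata reduction the butenolide is the large and propyl the small ketone substituent, so the (S)-catalyst should deliver hydride to the same face of both homotopic ketones and set both C1′ centres as R under reagent control (the diastereomeric C2 diol would serve equally).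

Step 9
Reactants: 17 (1′R,1′R)-bis(1-hydroxybutyl) bis(4-bromobutenolide) bis(TBS ether)
Product: 18 mono-acetate with (1′S)-acetoxybutyl on one arm and (1′R)-hydroxybutyl on the other
Conditions: PPh3 and DIAD (1.1 equiv each, premixed), AcOH, THF, 0 °C; diol 17 recovered and recycled
Reagents that add atoms: acetic acid, CC(=O)O
Why: Mitsunobu esterification inverts one of the two homotopic allylic carbinols by SN2 (1′R to 1′S), so with about one equivalent of preformed betaine the single possible mono-ester should be the statistical main product next to recoverable diol and some doubly inverted diacetate.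

Step 10
Reactants: 18 mono-acetate with (1′S)-acetoxybutyl on one arm and (1′R)-hydroxybutyl on the other
Product: 19 (1′S)/(1′R)-diacetate bis(TBS ether)
Conditions: Ac2O, pyridine, 4-(dimethylamino)pyridine (cat.), CH2Cl2, 0 °C to rt
Reagents that add atoms: acetic anhydride, CC(=O)OC(C)=O
Why: Standard O-acetylation esterifies the remaining (1′R) carbinol with retention, giving the two arms of opposite configuration.

Step 11
Reactants: 19 (1′S)/(1′R)-diacetate bis(TBS ether)
Product: 20 (1′S)/(1′R)-diacetate (6R,7R)-cyclobutane-6,7-diol
Conditions: HF (48% aq.), MeCN, rt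
Reagents that add atoms: none
Why: Acidic fluoride desilylation should remove both secondary TBS ethers without touching acetates, vinyl bromides or lactones.

Step 12
Reactants: 20 (1′S)/(1′R)-diacetate (6R,7R)-cyclobutane-6,7-diol
Product: 22 target CNP0266230.1, via C6/C7 bis(triflate) 21 (not isolated)
Conditions: Tf2O (2.4 equiv), 2,6-lutidine, CH2Cl2, −30 °C; then n-Bu4NBr (2.5 equiv), toluene, rt
Reagents that add atoms: tetrabutylammonium bromide, CCCC[N+](CCCC)(CCCC)CCCC.[Br-]
Why: Sulfonate displacement by bromide is SN2 with inversion at both C6 and C7, which places each bromine cis to C4 of the neighbouring spiro ring; ionisation is retarded by the acyloxy-bearing spiro carbons and bromide is too weak a base for elimination, while exchange at the vinylic C4–Br positions is degenerate.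

**Compound list**

1 | diethyl L-tartrate, diethyl (2R,3R)-2,3-dihydroxybutanedioate | CCOC(=O)[C@H](O)[C@@H](O)C(=O)OCC | starting material
2 | diethyl (2R,3R)-2,3-bis(tert-butyldimethylsilyloxy)butanedioate | CCOC(=O)[C@H](O[Si](C)(C)C(C)(C)C)[C@@H](O[Si](C)(C)C(C)(C)C)C(=O)OCC | intermediate
3 | (3R,4R)-3,4-bis(tert-butyldimethylsilyloxy)-1,2-bis(trimethylsilyloxy)cyclobut-1-ene (trans) | C[Si](C)(C)OC1=C(O[Si](C)(C)C)[C@H](O[Si](C)(C)C(C)(C)C)[C@H]1O[Si](C)(C)C(C)(C)C | intermediate
4 | (3R,4R)-3,4-bis(tert-butyldimethylsilyloxy)cyclobutane-1,2-dione (trans) | O=C1C(=O)[C@H](O[Si](C)(C)C(C)(C)C)[C@H]1O[Si](C)(C)C(C)(C)C | intermediate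
5 | methyl (E)-3-methoxyacrylate | CO/C=C/C(=O)OC | starting material
6 | methyl (E)-3-lithio-3-methoxyacrylate (lithium cis to the ester; not isolated) | CO/C([Li])=C/C(=O)OC | intermediate
7 | dilithium bis-alkoxide diester adduct: trans-cyclobutane-1,2-diolate carrying on C5A and C5B a (E)-1-methoxy-3-methoxy-3-oxoprop-1-enyl group, each trans to the neighbouring OTBS (not isolated) | [Li+].[Li+].COC(=O)/C=C(/OC)[C@@]1([O-])[C@H](O[Si](C)(C)C(C)(C)C)[C@@H](O[Si](C)(C)C(C)(C)C)[C@]1([O-])/C(OC)=C\C(=O)OC | intermediate
8 | key-step precursor, C2-symmetric dispiro bis(methyl tetronate) bis(TBS ether): adjacent cyclobutane carbons C5A and C5B are each C5 of a 4-methoxyfuran-2(5H)-one; OTBS on C6 and C7 (6R,7R, trans); O1A and O1B on opposite faces, each OTBS cis to the lactone oxygen and trans to C4 of the neighbouring spiro ring | C1=C(OC)[C@@]2(OC1=O)[C@H](O[Si](C)(C)C(C)(C)C)[C@@H](O[Si](C)(C)C(C)(C)C)[C@@]21OC(=O)C=C1OC | intermediate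
9 | butanoyl chloride | CCCC(Cl)=O | starting material
10 | N,O-dimethylhydroxylamine hydrochloride | CNOC.Cl | starting material
11 | N-methoxy-N-methylbutanamide | CCCC(=O)N(C)OC | intermediate
12 | 3A,3B-dilithio derivative of 8 (not isolated) | [Li]C1=C(OC)[C@@]2(OC1=O)[C@H](O[Si](C)(C)C(C)(C)C)[C@@H](O[Si](C)(C)C(C)(C)C)[C@@]21OC(=O)C([Li])=C1OC | intermediate
13 | bis(lithium N-methoxy-N-methyl hemiaminal alkoxide) at C1′A and C1′B (not isolated) | CCCC(O[Li])(N(C)OC)C1=C(OC)[C@@]2(OC1=O)[C@H](O[Si](C)(C)C(C)(C)C)[C@@H](O[Si](C)(C)C(C)(C)C)[C@@]21OC(=O)C(C(O[Li])(N(C)OC)CCC)=C1OC | intermediate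
14 | key-step product, 3A,3B-dibutanoyl dispiro bis(methyl tetronate) bis(TBS ether), core as in 8 | CCCC(=O)C1=C(OC)[C@@]2(OC1=O)[C@H](O[Si](C)(C)C(C)(C)C)[C@@H](O[Si](C)(C)C(C)(C)C)[C@@]21OC(=O)C(C(=O)CCC)=C1OC | intermediate
15 | dilithium bis(3-butanoyltetronate), 14 with both C4 methoxy groups cleaved to C4–O⁻ (not isolated) | [Li+].[Li+].CCCC(=O)C1=C([O-])[C@@]2(OC1=O)[C@H](O[Si](C)(C)C(C)(C)C)[C@@H](O[Si](C)(C)C(C)(C)C)[C@@]21OC(=O)C(C(=O)CCC)=C1[O-] | intermediate
16 | bis(4-bromo-3-butanoylbutenolide) bis(TBS ether), 14 with Br in place of both C4 methoxy groups | CCCC(=O)C1=C(Br)[C@@]2(OC1=O)[C@H](O[Si](C)(C)C(C)(C)C)[C@@H](O[Si](C)(C)C(C)(C)C)[C@@]21OC(=O)C(C(=O)CCC)=C1Br | intermediate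
17 | C2-symmetric (1′R,1′R)-bis(1-hydroxybutyl) bis(4-bromobutenolide) bis(TBS ether) | CCC[C@@H](O)C1=C(Br)[C@@]2(OC1=O)[C@H](O[Si](C)(C)C(C)(C)C)[C@@H](O[Si](C)(C)C(C)(C)C)[C@@]21OC(=O)C([C@@H](CCC)O)=C1Br | intermediate
18 | mono-acetate: (1′S)-1-acetoxybutyl on one arm, (1′R)-1-hydroxybutyl on the other, bis(TBS ether) | CCC[C@H](OC(C)=O)C1=C(Br)[C@@]2(OC1=O)[C@H](O[Si](C)(C)C(C)(C)C)[C@@H](O[Si](C)(C)C(C)(C)C)[C@@]21OC(=O)C([C@@H](CCC)O)=C1Br | intermediate
19 | (1′S)/(1′R)-diacetate bis(TBS ether) | CCC[C@H](OC(C)=O)C1=C(Br)[C@@]2(OC1=O)[C@H](O[Si](C)(C)C(C)(C)C)[C@@H](O[Si](C)(C)C(C)(C)C)[C@@]21OC(=O)C([C@@H](CCC)OC(C)=O)=C1Br | intermediate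
20 | (1′S)/(1′R)-diacetate (6R,7R)-cyclobutane-6,7-diol, each OH cis to the lactone oxygen of the neighbouring spiro carbon | CCC[C@H](OC(C)=O)C1=C(Br)[C@@]2(OC1=O)[C@H](O)[C@@H](O)[C@@]21OC(=O)C([C@@H](CCC)OC(C)=O)=C1Br | intermediate
21 | (6R,7R)-bis(trifluoromethanesulfonate) of 20 (not isolated) | CCC[C@H](OC(C)=O)C1=C(Br)[C@@]2(OC1=O)[C@H](OS(=O)(=O)C(F)(F)F)[C@@H](OS(=O)(=O)C(F)(F)F)[C@@]21OC(=O)C([C@@H](CCC)OC(C)=O)=C1Br | intermediate
22 | CNP0266230.1: dispiro bis(4-bromobutenolide) with trans C6/C7 bromides (6R,7R), each Br cis to C4 of the neighbouring spiro ring, C5A and C5B both S, one (1′S)- and one (1′R)-1-acetoxybutyl arm | CCC[C@H](OC(C)=O)C1=C(Br)[C@@]2(OC1=O)[C@@H](Br)[C@H](Br)[C@@]21OC(=O)C([C@@H](CCC)OC(C)=O)=C1Br | target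

**Step count.** Total: 12 steps. Longest linear sequence: 11 steps (steps 1–4 and 6–12, from diethyl L-tartrate); step 5 is a one-step side branch.

**Steps most likely to fail**

1. Step 12. Bromide must enter C6 and C7 from the face that carries C4A or C4B of the neighbouring spiro ring, so substitution may be outrun by ionisation of a triflate (ring contraction or elimination), or the product may epimerise through further bromide exchange. The fallback sets out from diol 20 and comes back at target 22. It is an Appel-type deoxybromination (PPh3, CBr4, 2,6-lutidine, toluene, 0 to 60 °C): each carbinol is activated as an alkoxyphosphonium ion and bromide is delivered with inversion inside the ion pair, so no sulfonate ester and no excess of free bromide is present. No new compound lies on this path (F0).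

2. Step 4. The basic vinyllithium may enolise the α-silyloxy ketones (loss of silanolate towards a cyclobutenedione), the 2-oxidocyclobutanone formed after the first addition may ring-contract before the second addition, or the facial selectivity of the second addition may be poor. The fallback sets out from dione 4 and comes back at precursor 8. The smaller and less basic sp nucleophile LiC≡CCO2Me (methyl propiolate, LiN(SiMe3)2, THF, −78 °C) is added twice, again anti to the neighbouring silyloxy groups, to give the bis(propargylic alcohol) dimethyl 3,3′-[(3R,4R)-1,2-dihydroxy-3,4-bis(tert-butyldimethylsilyloxy)cyclobutane-1,2-diyl]bis(prop-2-ynoate) F1. NaOMe in MeOH then adds methoxide to each ynoate, and the γ-hydroxy (E)-β-methoxy enoates lactonise to the two methyl tetronates of 8.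

3. Step 6. The hindered, chelated C3 vinyllithium may deprotonate the amide at its α-CH2 or stop after one acyl transfer, so that mono-ketone or starting material is returned. The fallback sets out from 8 and comes back at diketone 14. The dilithio species 12 is generated as before and trapped with two molecules of butanal to give the 3A,3B-bis(1-hydroxybutyl) dispiro bis(methyl tetronate) bis(TBS ether) F2 as a mixture of C1′ epimers. Dess–Martin periodinane then oxidises both carbinols to 14; carbonyl addition followed by oxidation is the best documented entry to 3-acyl-4-methoxybutenolides.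

**Further compounds**

F0 | step 12 | none | none
F1 | step 4 | dimethyl 3,3′-[(3R,4R)-1,2-dihydroxy-3,4-bis(tert-butyldimethylsilyloxy)cyclobutane-1,2-diyl]bis(prop-2-ynoate), each alkynyl group trans to the neighbouring silyloxy group | COC(=O)C#C[C@@]1(O)[C@H](O[Si](C)(C)C(C)(C)C)[C@@H](O[Si](C)(C)C(C)(C)C)[C@]1(O)C#CC(=O)OC
F2 | step 6 | 3A,3B-bis(1-hydroxybutyl) dispiro bis(methyl tetronate) bis(TBS ether), mixture of C1′ epimers | CCCC(O)C1=C(OC)[C@@]2(OC1=O)[C@H](O[Si](C)(C)C(C)(C)C)[C@@H](O[Si](C)(C)C(C)(C)C)[C@@]21OC(=O)C(C(O)CCC)=C1OC
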